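**Plan**

1. Numbering and enabling feature: ring C1 (carries C7), C2 (OAc), C3 (OAng), C4 (CH3), C5, C6 (CH2); chain C7(=C14H2)–C8(OAng)–C9–C10–C11. In ring C1–C6, a carbon substituent on C1, oxygens on C2 and C3 and a C4=C5 alkene (the later epoxide) beside the C4 methyl are exactly the cyclohex-3-enecarbaldehyde that a 3,4-dioxygenated 2-methyl-2-vinyl-3,4-dihydro-2H-pyran gives by a Claisen shift.
2. Retrosynthesis: both epoxides and the three esters are taken off; C7–C8 is cut (alkenyl triflate + 4-methylpent-3-enal); ring bond C1–C6 is cut with the O–C4 bond restored (retro-Claisen) to a vinyl dihydropyran; its O–CH= bond is cut to an alkynol; methyl and vinyl are cut from the carbinol carbon back to D-erythronolactone acetonide.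
3. Forward: dioxolane from the chiral pool, pyran by tungsten-catalysed alkynol cycloisomerisation, carbocycle by the Claisen step (the pyran opens), chain joined at C7–C8 by Nozaki–Hiyama–Kishi coupling, then ring epoxide, esters and the side-chain epoxide last.
4. Stereochemistry: C2 and C3 from D-erythronolactone; the quaternary pyran carbon by chelation-controlled MeMgBr addition; C1 by transfer from that centre in the Claisen step; C8 by CBS reduction; C4/C5 by the 3-OH-directed epoxidation; C10 by Shi epoxidation.

Key step: step 9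

Remark: Ang = angeloyl, (Z)-2-methylbut-2-enoyl. The L-fructose-derived Shi ketone is assumed to give the (10S)-epoxide, the mirror image of the sense known for the D-fructose-derived ketone with R–CH=C(CH3)2 alkenes.

**Route**

Step 1
Reactants: 1 2,3-O-isopropylidene-D-erythronolactone
Product: 2 (4R,5R)-5-(hydroxymethyl)-N-methoxy-N,2,2-trimethyl-1,3-dioxolane-4-carboxamide
Conditions: MeNH(OMe)·HCl, AlMe3, CH2Cl2, 0 °C to rt
Reagents that add atoms: N,O-dimethylhydroxylamine hydrochloride, CNOC.Cl
Why: Weinreb aminolysis: the aluminium amide made in the flask from AlMe3 and the amine salt opens the lactone at the acyl carbon, which leaves both dioxolane stereocentres untouched and frees the primary hydroxyl.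

Step 2
Reactants: 2 hydroxy Weinreb amide
Product: 3 (4R,5R)-5-{[tert-butyl(dimethyl)silyl]oxymethyl}-N-methoxy-N,2,2-trimethyl-1,3-dioxolane-4-carboxamide
Conditions: t-BuMe2SiCl, imidazole, DMF, 0 °C to rt
Reagents that add atoms: tert-butyldimethylsilyl chloride, CC(C)(C)[Si](C)(C)Cl
Why: Silyl ether formation at the unhindered primary hydroxyl prevents relactonisation of the hydroxy amide and masks the only acidic proton before the two Grignard additions.

Step 3
Reactants: 3 silylated Weinreb amide; 4 vinylmagnesium bromide
Product: 5 1-[(4R,5R)-5-{[tert-butyl(dimethyl)silyl]oxymethyl}-2,2-dimethyl-1,3-dioxolan-4-yl]prop-2-en-1-one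
Conditions: CH2=CHMgBr, THF, −78 to 0 °C; inverse quench into cold aq. KHSO4
Reagents that add atoms: vinylmagnesium bromide (4), C=C[Mg]Br
Why: Weinreb ketone synthesis: the magnesium-chelated tetrahedral adduct survives until work-up so that addition stops at the ketone, and the cold acidic inverse quench removes the liberated amine before it can add to the new enone in conjugate fashion.

Step 4
Reactants: 5 vinyl ketone; 6 methylmagnesium bromide
Product: 7 (2S)-2-[(4R,5R)-5-{[tert-butyl(dimethyl)silyl]oxymethyl}-2,2-dimethyl-1,3-dioxolan-4-yl]but-3-en-2-ol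
Conditions: MeMgBr (Et2O solution), CH2Cl2, −78 °C
Reagents that add atoms: methylmagnesium bromide (6), C[Mg]Br
Why: Chelation-controlled (Cram chelate) 1,2-addition of a Grignard reagent to an α-alkoxy ketone: in the weakly coordinating solvent magnesium should bridge the carbonyl oxygen and the adjacent dioxolane oxygen, so that the hard methyl nucleophile adds to the carbonyl carbon from the face turned away from dioxolane carbon C5 and sets the (S)-carbinol, the configuration that later holds the vinyl group trans to the dioxolane oxygens.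

Step 5
Reactants: 7 silyl ether
Product: 8 (2S)-2-[(4R,5R)-5-(hydroxymethyl)-2,2-dimethyl-1,3-dioxolan-4-yl]but-3-en-2-ol
Conditions: Bu4NF, THF, 0 °C to rt
Reagents that add atoms: none
Why: Fluoride-induced cleavage of the silyl ether, driven by the Si–F bond, frees the primary alcohol while the acetonide and the tertiary allylic alcohol are inert to Bu4NF.

Step 6
Reactants: 8 diol
Product: 10 lactol (3aS,6S,6aR)-2,2,6-trimethyl-6-vinyltetrahydrofuro[3,4-d][1,3]dioxol-4-ol as an anomeric mixture, via hydroxy aldehyde 9 (not isolated)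
Conditions: IBX, DMSO, rt
Reagents that add atoms: none
Why: IBX oxidation of the primary alcohol of a 1,4-diol: the tertiary hydroxyl cannot be oxidised and closes onto aldehyde 9 to give the γ-lactol, the stage at which IBX oxidations of 1,4-diols stop at room temperature.

Step 7
Reactants: 10 lactol; 11 dimethyl (1-diazo-2-oxopropyl)phosphonate
Product: 12 (2S)-2-[(4R,5R)-5-ethynyl-2,2-dimethyl-1,3-dioxolan-4-yl]but-3-en-2-ol
Conditions: K2CO3, MeOH, rt to 45 °C
Reagents that add atoms: dimethyl (1-diazo-2-oxopropyl)phosphonate (11), CC(=O)C(=[N+]=[N-])P(=O)(OC)OC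
Why: Ohira–Bestmann alkynylation (Seyferth–Gilbert homologation) of a lactol, which reacts through its small equilibrium share of open aldehyde 9, so that the mild K2CO3/MeOH conditions should not epimerise the α-alkoxy stereocentre.

Step 8
Reactants: 12 alkynol
Product: 13 (3aR,4S,7aR)-2,2,4-trimethyl-4-vinyl-3a,7a-dihydro-4H-[1,3]dioxolo[4,5-c]pyran (vinyl trans to the dioxolane oxygens)
Conditions: W(CO)6 (25 mol %), DABCO, THF, hν (350 nm), 60 °C
Reagents that add atoms: none
Why: Tungsten-catalysed endo-selective cycloisomerisation of a pent-4-yn-1-ol: photolytically generated W(CO)5 (zerovalent tungsten) turns the terminal alkyne into a vinylidene whose electrophilic carbon is attacked by the tertiary hydroxyl, which closes the six-membered enol ether in the way established for glycal synthesis from acetonide-protected alkynols and leaves all stereocentres untouched.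

Step 9
Reactants: 13 vinyl dihydropyran
Product: 14 (1R,5S,6R)-5,6-(isopropylidenedioxy)-4-methylcyclohex-3-ene-1-carbaldehyde (all-cis)
Conditions: PhMe (degassed), 210 °C, sealed silylated glass tube
Reagents that add atoms: none
Why: Heating drives a concerted, suprafacial [3,3]-sigmatropic (Claisen) reorganisation of the allyl vinyl ether unit CH2=CH–C(CH3)–O–CH=CH held in the pyran: a σ-bond grows between the terminal vinyl carbon (later C6) and the nucleophilic carbon β to the ring oxygen (later C1) as the O–C(quaternary) bond is given up, and the formyl C=O that appears makes the change irreversible. The closest known reaction type is the thermal Claisen rearrangement of 2-alkenyl-3,4-dihydro-2H-pyrans (C-vinyl glycals) to cyclohex-3-enecarbaldehydes. The six-membered carbocycle closes through a boat-shaped six-centre transition state of bicyclo[2.2.2]octane type, in which the vinyl group bridges the 2- and 5-positions of the pyran, so that the heterocycle is traded for the carbocycle in one pericyclic event without charged intermediates. The one new stereocentre, C1, is controlled by the quaternary carbon of 13: the vinyl group is tethered to the ring face anti to both dioxolane oxygens, the C1–C6 bond can only form on that face, and the formyl group is therefore left syn to the C2 and C3 oxygens. The step needs this diastereoselectivity, which the intramolecular geometry secures, and chemoselectivity over ionisation of the tertiary allylic C–O bond or retro-hetero-Diels–Alder cleavage, which the acid-free medium, the electron-rich enol ether and the weak tertiary allylic ether bond (both lowering the pericyclic barrier) should secure.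

Step 10
Reactants: 14 aldehyde; 6 methylmagnesium bromide
Product: 15 1-[5,6-(isopropylidenedioxy)-4-methylcyclohex-3-en-1-yl]ethan-1-ol, ring configured as in 14, both carbinol epimers
Conditions: MeMgBr, THF, −78 °C
Reagents that add atoms: methylmagnesium bromide (6), C[Mg]Br
Why: Grignard 1,2-addition to an aldehyde, which at −78 °C is much faster than enolisation and therefore keeps the C1 configuration; the new carbinol centre forms as a mixture that is removed by the oxidation in step 11.

Step 11
Reactants: 15 secondary alcohol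
Product: 16 1-[(1R,5S,6R)-5,6-(isopropylidenedioxy)-4-methylcyclohex-3-en-1-yl]ethan-1-one
Conditions: Dess–Martin periodinane, NaHCO3, CH2Cl2, 0 °C to rt
Reagents that add atoms: none
Why: Dess–Martin oxidation of the secondary alcohol under buffered, essentially neutral conditions gives the methyl ketone without epimerising C1 or eliminating the β-alkoxy group.

Step 12
Reactants: 16 methyl ketone
Product: 17 1-[(1R,5S,6R)-5,6-(isopropylidenedioxy)-4-methylcyclohex-3-en-1-yl]ethenyl trifluoromethanesulfonate
Conditions: KN(SiMe3)2, THF, −78 °C; PhNTf2, −78 to 0 °C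
Reagents that add atoms: N-phenylbis(trifluoromethanesulfonimide), O=S(=O)(N(c1ccccc1)S(=O)(=O)C(F)(F)F)C(F)(F)F
Why: Kinetic deprotonation by the bulky amide base at −78 °C occurs at the methyl group and not at the hindered C1 methine, and O-sulfonylation of the potassium enolate (enol triflate formation) gives the 1,1-disubstituted alkenyl triflate with C1 untouched.

Step 13
Reactants: 18 4-methylpent-3-en-1-ol
Product: 19 4-methylpent-3-enal
Conditions: Dess–Martin periodinane, NaHCO3, CH2Cl2, 0 °C
Reagents that add atoms: none
Why: Dess–Martin oxidation of a primary homoallylic alcohol under NaHCO3 buffering gives the β,γ-unsaturated aldehyde without migration of the alkene into conjugation, and the volatile aldehyde is used at once as a solution.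

Step 14
Reactants: 17 alkenyl triflate; 19 4-methylpent-3-enal
Product: 20 6-methyl-2-[5,6-(isopropylidenedioxy)-4-methylcyclohex-3-en-1-yl]hepta-1,5-dien-3-ol, ring configured as in 14, both C8 epimers
Conditions: CrCl2 (4 equiv), NiCl2 (2 mol %), DMF, rt
Reagents that add atoms: none
Why: Nozaki–Hiyama–Kishi coupling: zerovalent nickel formed in the flask inserts into the alkenyl C–OTf bond and transmetallation gives an alkenylchromium species that adds only to the aldehyde under neutral conditions which the enolisable β,γ-unsaturated aldehyde and the acetonide tolerate; the C8 configuration is not controlled here and is set in steps 15 and 16.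

Step 15
Reactants: 20 allylic alcohol
Product: 21 6-methyl-2-[5,6-(isopropylidenedioxy)-4-methylcyclohex-3-en-1-yl]hepta-1,5-dien-3-one, ring configured as in 14
Conditions: Dess–Martin periodinane, NaHCO3, CH2Cl2, 0 °C
Reagents that add atoms: none
Why: Dess–Martin oxidation of the allylic alcohol converges both C8 epimers on one α-methylene ketone, and the buffered conditions should keep the skipped C10=C11 alkene out of conjugation.

Step 16
Reactants: 21 enone
Product: 22 (3S)-6-methyl-2-[5,6-(isopropylidenedioxy)-4-methylcyclohex-3-en-1-yl]hepta-1,5-dien-3-ol, ring configured as in 14 (C8 = S)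
Conditions: (R)-2-methyl-CBS-oxazaborolidine (20 mol %), catecholborane, PhMe, −78 °C
Reagents that add atoms: none
Why: Corey–Bakshi–Shibata reduction: the α-branched alkenyl group (C7) acts as the large and the C9 methylene as the small carbonyl substituent, so that the (R)-oxazaborolidine should deliver hydride to the face that gives the (8S)-alcohol under reagent control, while catecholborane at −78 °C does not hydroborate the alkenes.

Step 17
Reactants: 22 (8S)-alcohol; 23 angelic acid
Product: 24 (3S)-6-methyl-2-[5,6-(isopropylidenedioxy)-4-methylcyclohex-3-en-1-yl]hepta-1,5-dien-3-yl (Z)-2-methylbut-2-enoate, ring configured as in 14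
Conditions: angelic acid, 2,4,6-Cl3C6H2COCl, Et3N, PhMe, rt, filtered from Et3N·HCl; then 22, 80 °C
Reagents that add atoms: angelic acid (23), C/C=C(/C)C(=O)O
Why: Yamaguchi-type esterification through the preformed mixed 2,4,6-trichlorobenzoic anhydride without a nucleophilic catalyst acylates the C8 hydroxyl with retention and avoids the Z to E isomerisation of the angeloyl group to tigloyl that acid chlorides or 4-(dimethylamino)pyridine cause.

Step 18
Reactants: 24 acetonide
Product: 25 (3S)-2-[5,6-dihydroxy-4-methylcyclohex-3-en-1-yl]-6-methylhepta-1,5-dien-3-yl (Z)-2-methylbut-2-enoate, ring carbons configured as in 14 (C1 side chain, 2-OH and 3-OH all cis)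
Conditions: AcOH–H2O (4:1), 45 °C
Reagents that add atoms: none
Why: Acid-catalysed acetal hydrolysis in aqueous acetic acid removes the isopropylidene group under conditions mild enough for the allylic angelate, the skipped diene and the ring alkene.

Step 19
Reactants: 25 diol; 26 trimethyl orthoacetate
Product: 28 2-O-acetyl derivative of diol 25 (target numbering: 2-OAc and free 3-OH), via cyclic orthoester 27 (not isolated)
Conditions: MeC(OMe)3, PPTS (cat.), CH2Cl2, rt; then AcOH–H2O (4:1), rt
Reagents that add atoms: trimethyl orthoacetate (26), COC(C)(OC)OC; water, O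
Why: Orthoester exchange with the cis-diol and mild acid hydrolysis of the cyclic orthoester: such orthoesters on six-membered rings open to the axial ester and equatorial alcohol, and since O2 is axial when the C1 side chain is equatorial the acetyl group should end on O2 and leave the allylic 3-OH free, with no stereocentre touched.

Step 20
Reactants: 28 hydroxy acetate
Product: 29 4,5-epoxide of 28 with the epoxide oxygen cis to 3-OH (target lacking the 3-O-angeloyl group and the 10,11-epoxide)
Conditions: VO(acac)2 (5 mol %), t-BuOOH, CH2Cl2, 0 °C to rt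
Reagents that add atoms: tert-butyl hydroperoxide, CC(C)(C)OO
Why: Vanadium-catalysed hydroxyl-directed epoxidation: the alkoxide–peroxide complex on the allylic C3 oxygen delivers oxygen to the C4=C5 face syn to that hydroxyl, which sets C4 and C5 on the all-cis face, and the alkenes without a free allylic hydroxyl (C7=C14, C10=C11 and the angelate) are not touched.

Step 21
Reactants: 29 epoxy alcohol; 23 angelic acid
Product: 30 3-O-angeloyl derivative of 29 (the target with a C10=C11 alkene in place of the side-chain epoxide)
Conditions: angelic acid, 2,4,6-Cl3C6H2COCl, Et3N, PhMe, rt, filtered from Et3N·HCl; then 29, 80 °C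
Reagents that add atoms: angelic acid (23), C/C=C(/C)C(=O)O
Why: The same mixed-anhydride (Yamaguchi-type) angeloylation acylates the hindered C3 hydroxyl with retention under base-poor conditions that should neither open the epoxide nor move the neighbouring acetyl group.

Step 22
Reactants: 30 diene bis-angelate
Product: 31 CNP0118696.1, (1S,2R,3R,4S,5S,8S,10S)-2-acetoxy-3,8-bis[(Z)-2-methylbut-2-enoyloxy]-4,5:10,11-diepoxybisabol-7(14)-ene in the numbering of the plan
Conditions: L-fructose-derived Shi ketone (1,2:4,5-di-O-isopropylidene-β-L-erythro-2,3-hexodiulo-2,6-pyranose, 30 mol %), KHSO5 (as 2KHSO5·KHSO4·K2SO4), K2CO3, Bu4NHSO4, MeCN–CH2(OMe)2 / aq. Na2B4O7 buffer (pH 10.5), 0 °C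
Reagents that add atoms: potassium peroxymonosulfate, [K+].[O-]S(=O)(=O)OO
Why: Shi asymmetric epoxidation: the chiral dioxirane formed from the ketone and KHSO5 reacts only with the electron-rich trisubstituted C10=C11 alkene (the allylic-ester C7=C14 alkene and the two conjugated angelate alkenes are electron-poor) and, through the spiro transition state of the L-configured ketone, should give the (10S)-epoxide under reagent control.

**Compound list**

1 | 2,3-O-isopropylidene-D-erythronolactone | O=C1OC[C@H]2OC(C)(C)O[C@@H]12 | starting material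
2 | (4R,5R)-5-(hydroxymethyl)-N-methoxy-N,2,2-trimethyl-1,3-dioxolane-4-carboxamide | CON(C)C(=O)[C@@H]1OC(C)(C)O[C@@H]1CO | intermediate
3 | (4R,5R)-5-{[tert-butyl(dimethyl)silyl]oxymethyl}-N-methoxy-N,2,2-trimethyl-1,3-dioxolane-4-carboxamide | CON(C)C(=O)[C@@H]1OC(C)(C)O[C@@H]1CO[Si](C)(C)C(C)(C)C | intermediate
4 | vinylmagnesium bromide | C=C[Mg]Br | starting material
5 | 1-[(4R,5R)-5-{[tert-butyl(dimethyl)silyl]oxymethyl}-2,2-dimethyl-1,3-dioxolan-4-yl]prop-2-en-1-one | C=CC(=O)[C@@H]1OC(C)(C)O[C@@H]1CO[Si](C)(C)C(C)(C)C | intermediate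
6 | methylmagnesium bromide | C[Mg]Br | starting material
7 | (2S)-2-[(4R,5R)-5-{[tert-butyl(dimethyl)silyl]oxymethyl}-2,2-dimethyl-1,3-dioxolan-4-yl]but-3-en-2-ol | C=C[C@](C)(O)[C@@H]1OC(C)(C)O[C@@H]1CO[Si](C)(C)C(C)(C)C | intermediate
8 | (2S)-2-[(4R,5R)-5-(hydroxymethyl)-2,2-dimethyl-1,3-dioxolan-4-yl]but-3-en-2-ol | C=C[C@](C)(O)[C@@H]1OC(C)(C)O[C@@H]1CO | intermediate
9 | (4S,5R)-5-[(2S)-2-hydroxybut-3-en-2-yl]-2,2-dimethyl-1,3-dioxolane-4-carbaldehyde | C=C[C@](C)(O)[C@@H]1OC(C)(C)O[C@@H]1C=O | intermediate (not isolated)
10 | (3aS,6S,6aR)-2,2,6-trimethyl-6-vinyltetrahydrofuro[3,4-d][1,3]dioxol-4-ol, anomeric mixture | C=C[C@]1(C)OC(O)[C@H]2OC(C)(C)O[C@@H]12 | intermediate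
11 | dimethyl (1-diazo-2-oxopropyl)phosphonate | CC(=O)C(=[N+]=[N-])P(=O)(OC)OC | starting material
12 | (2S)-2-[(4R,5R)-5-ethynyl-2,2-dimethyl-1,3-dioxolan-4-yl]but-3-en-2-ol | C=C[C@](C)(O)[C@@H]1OC(C)(C)O[C@@H]1C#C | intermediate
13 | (3aR,4S,7aR)-2,2,4-trimethyl-4-vinyl-3a,7a-dihydro-4H-[1,3]dioxolo[4,5-c]pyran | C=C[C@]1(C)OC=C[C@H]2OC(C)(C)O[C@@H]12 | intermediate
14 | (1R,5S,6R)-5,6-(isopropylidenedioxy)-4-methylcyclohex-3-ene-1-carbaldehyde, all-cis | O=C[C@@H]1CC=C(C)[C@@H]2OC(C)(C)O[C@H]12 | intermediate
15 | 1-[5,6-(isopropylidenedioxy)-4-methylcyclohex-3-en-1-yl]ethan-1-ol, ring as in 14, carbinol epimers | CC(O)[C@@H]1CC=C(C)[C@@H]2OC(C)(C)O[C@H]12 | intermediate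
16 | 1-[(1R,5S,6R)-5,6-(isopropylidenedioxy)-4-methylcyclohex-3-en-1-yl]ethan-1-one | CC(=O)[C@@H]1CC=C(C)[C@@H]2OC(C)(C)O[C@H]12 | intermediate
17 | 1-[(1R,5S,6R)-5,6-(isopropylidenedioxy)-4-methylcyclohex-3-en-1-yl]ethenyl trifluoromethanesulfonate | C=C(OS(=O)(=O)C(F)(F)F)[C@@H]1CC=C(C)[C@@H]2OC(C)(C)O[C@H]12 | intermediate
18 | 4-methylpent-3-en-1-ol | CC(C)=CCCO | starting material
19 | 4-methylpent-3-enal | CC(C)=CCC=O | intermediate
20 | 6-methyl-2-[5,6-(isopropylidenedioxy)-4-methylcyclohex-3-en-1-yl]hepta-1,5-dien-3-ol, ring as in 14, C8 epimers | C=C(C(O)CC=C(C)C)[C@@H]1CC=C(C)[C@@H]2OC(C)(C)O[C@H]12 | intermediate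
21 | 6-methyl-2-[5,6-(isopropylidenedioxy)-4-methylcyclohex-3-en-1-yl]hepta-1,5-dien-3-one, ring as in 14 | C=C(C(=O)CC=C(C)C)[C@@H]1CC=C(C)[C@@H]2OC(C)(C)O[C@H]12 | intermediate
22 | (3S)-6-methyl-2-[5,6-(isopropylidenedioxy)-4-methylcyclohex-3-en-1-yl]hepta-1,5-dien-3-ol, ring as in 14 | C=C([C@H](CC=C(C)C)O)[C@@H]1CC=C(C)[C@@H]2OC(C)(C)O[C@H]12 | intermediate
23 | angelic acid, (Z)-2-methylbut-2-enoic acid | C/C=C(/C)C(=O)O | starting material
24 | 8-O-angeloyl derivative of 22 | C=C([C@H](CC=C(C)C)OC(=O)/C(C)=C\C)[C@@H]1CC=C(C)[C@@H]2OC(C)(C)O[C@H]12 | intermediate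
25 | 2,3-cis-diol from 24 (C1 side chain, 2-OH, 3-OH all cis; 8-OAng) | C=C([C@H](CC=C(C)C)OC(=O)/C(C)=C\C)[C@@H]1CC=C(C)[C@H](O)[C@@H]1O | intermediate
26 | trimethyl orthoacetate | COC(C)(OC)OC | starting material
27 | cyclic 2,3-O-(1-methoxyethylidene) orthoester of 25 | C=C([C@H](CC=C(C)C)OC(=O)/C(C)=C\C)[C@@H]1CC=C(C)[C@@H]2OC(C)(OC)O[C@H]12 | intermediate (not isolated)
28 | 2-O-acetyl derivative of 25 (3-OH free) | C=C([C@H](CC=C(C)C)OC(=O)/C(C)=C\C)[C@@H]1CC=C(C)[C@H](O)[C@@H]1OC(C)=O | intermediate
29 | 4,5-epoxide of 28, epoxide oxygen cis to 3-OH | C=C([C@H](CC=C(C)C)OC(=O)/C(C)=C\C)[C@@H]1C[C@@H]2O[C@]2(C)[C@H](O)[C@@H]1OC(C)=O | intermediate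
30 | 3-O-angeloyl derivative of 29 (C10=C11 alkene) | C=C([C@H](CC=C(C)C)OC(=O)/C(C)=C\C)[C@@H]1C[C@@H]2O[C@]2(C)[C@H](OC(=O)/C(C)=C\C)[C@@H]1OC(C)=O | intermediate
31 | CNP0118696.1, (1S,2R,3R,4S,5S,8S,10S)-2-acetoxy-3,8-bis(angeloyloxy)-4,5:10,11-diepoxybisabol-7(14)-ene (numbering of the plan) | C=C([C@H](C[C@@H]1OC1(C)C)OC(=O)/C(C)=C\C)[C@@H]1C[C@@H]2O[C@]2(C)[C@H](OC(=O)/C(C)=C\C)[C@@H]1OC(C)=O | target

**Step count and risks**

Total: 22 steps. Longest linear sequence: 21 steps (1 to 31 through steps 1–12 and 14–22); step 13 prepares aldehyde 19.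

Steps most likely to fail:

Step 4, facial selectivity of the methyl addition. The open (Felkin–Anh) pathway may compete with or override the magnesium chelate, which would erode or invert the configuration of the carbinol. The fallback sets out from 3 and returns at 7, and introduces the two carbon groups in the opposite order. MeMgBr (THF, 0 °C) converts Weinreb amide 3 into the methyl ketone 1-[(4R,5R)-5-{[tert-butyl(dimethyl)silyl]oxymethyl}-2,2-dimethyl-1,3-dioxolan-4-yl]ethan-1-one F1. Vinylmagnesium bromide in THF at −78 °C then adds through the same non-chelated transition state; because methyl and vinyl have changed roles, attack on that face leads to 7.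

Step 8, ring closure by the hindered tertiary hydroxyl. Attack of the tertiary alcohol on the tungsten vinylidene may be slow, so that catalyst decay, incomplete conversion or exo closure take over. The fallback sets out from lactol 10 and returns at 13 by known carbohydrate chemistry. Wittig methoxymethylenation (MeOCH2PPh3Cl, KOtBu, THF) gives the enol ether (2S)-2-[(4R,5R)-5-(2-methoxyethenyl)-2,2-dimethyl-1,3-dioxolan-4-yl]but-3-en-2-ol F2. Mild hydrolysis (PPTS, THF–H2O) gives the 2-deoxy pyranose lactol (3aR,4S,7aR)-2,2,4-trimethyl-4-vinyltetrahydro-4H-[1,3]dioxolo[4,5-c]pyran-6-ol F3. Dehydration of this lactol through its anomeric mesylate (MsCl, Et3N, CH2Cl2, −40 °C to reflux) gives enol ether 13.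

Step 19, regiochemistry of the mono-acetylation. The orthoester may open in the other sense, or the acetyl group may migrate to O3, which would place acetate and angelate on the wrong oxygens. The fallback sets out from diol 25 and returns at 28. The more accessible allylic, pseudo-equatorial 3-OH is silylated selectively (Et3SiCl, imidazole, CH2Cl2, −20 °C) to the 3-O-triethylsilyl ether of 25 F4. The remaining 2-OH is acetylated (Ac2O, pyridine, 4-(dimethylamino)pyridine) to the 2-O-acetyl-3-O-triethylsilyl derivative of 25 F5. The silyl group is then removed under non-basic conditions (HF·pyridine, THF, 0 °C) to give 28.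

**Further compounds**

F1 | step 4 | 1-[(4R,5R)-5-{[tert-butyl(dimethyl)silyl]oxymethyl}-2,2-dimethyl-1,3-dioxolan-4-yl]ethan-1-one | CC(=O)[C@@H]1OC(C)(C)O[C@@H]1CO[Si](C)(C)C(C)(C)C
F2 | step 8 | (2S)-2-[(4R,5R)-5-(2-methoxyethenyl)-2,2-dimethyl-1,3-dioxolan-4-yl]but-3-en-2-ol, E/Z mixture | C=C[C@](C)(O)[C@@H]1OC(C)(C)O[C@@H]1C=COC
F3 | step 8 | (3aR,4S,7aR)-2,2,4-trimethyl-4-vinyltetrahydro-4H-[1,3]dioxolo[4,5-c]pyran-6-ol, anomeric mixture | C=C[C@]1(C)OC(O)C[C@H]2OC(C)(C)O[C@@H]12
F4 | step 19 | 3-O-triethylsilyl ether of 25 | C=C([C@H](CC=C(C)C)OC(=O)/C(C)=C\C)[C@@H]1CC=C(C)[C@H](O[Si](CC)(CC)CC)[C@@H]1O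
F5 | step 19 | 2-O-acetyl-3-O-triethylsilyl derivative of 25 | C=C([C@H](CC=C(C)C)OC(=O)/C(C)=C\C)[C@@H]1CC=C(C)[C@H](O[Si](CC)(CC)CC)[C@@H]1OC(C)=O
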